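(The readings are simulated for substances that don't exist; scatter was added.)

Late in Wednesday's run the product J still climbs, with 64.7% of the substrate Z charged at 8.00 min and 76.1% at 15.0 min, but the climb has slowed.

the same everywhere: G 200 mM (held); D 6.7 mM

| flask | Z | remark | time |
|---|---|---|---|
| Wednesday's | 1.1 M | run made earlier |  |
| flask | 2.3 M |  | 12 min |

- Wednesday's (time / min: J / %): 1.00: 19.6; 2.00: 33.2; 4.00: 48.3; 8.00: 64.7; 15.0: 76.1

(each reading ± 1 percentage point)

1. J at 12 min, in percent of the Z charged
2. concentration of E in solution at 12 min, in percent of saturation

- the numbers in the tables scatter by 1 percentage point (one standard deviation)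
- at the start none of G is in solution
- E is what G becomes in solution

I measure each run in lifetimes of Z spent: the logarithm of one over the fraction of Z left. On Wednesday's readings one lifetime of Z lasts 4.58 min at first and 17.9 min late, longer. I consider two readings of this: Z thinning stretches it, or Z decays pseudo-first-order against a clock, such as the catalyst D fading.

Turn the question round: for this flask, with twice Wednesday's Z and the same D and G, to convert a larger fraction by 12 min than Wednesday's run, its lifetime of Z must on average be shorter than Wednesday's over that time. I commit to the clock, which carries the count over unchanged. Interpolated in the logarithm of time, Wednesday's readings give 1.29 at 12 min, the lifetimes of Z spent by then. I assume this flask spends the same count, so I expect J near 72.5%. Wednesday's readings hold no measure of E, so I give no figure for it.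

The forecast differs: “Taking second order, doubling Z gives kZ₀t ≈ 5.5 at 12 min, so about 84%”. It states 83% and E at 95% of saturation. Its J needs 1.77 lifetimes, more than my count.

The flask gives J 69.1% and E 47.0% of saturation. Its Z left, 31% of the charge, is 1.17 lifetimes, fewer than my count.

    G ⇌ E, rate k1*(csat - [E]) (kL = 0.0720 s⁻¹)
    Z + E + D → D + J (k = 10.0 M⁻² s⁻¹)
    2 D → Q (k = 0.620 M⁻¹ s⁻¹)
    2 E → L (k = 0.400 M⁻¹ s⁻¹)
    D → X (k = 3.00 × 10⁻⁴ s⁻¹)

A neighbouring flask holds a quarter of this flask's Z, 0.57 M, with D, G and the time unchanged. Carrying the count over again gives it J 72.5%. It gives 74.0% and keeps 26% of its Z, which is 1.35 lifetimes, more than the flask's.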